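## The problem

The target 29 is an isoflavan: a chroman (ring A fused to the oxygen heterocycle, ring C) that carries ring B on C3, and ring B is fused through C3′ and C4′ to a 2,2-dimethyl-2H-pyran (ring D). Ring A has a free hydroxyl on C7 and a prenyl group on C8, held between O7 and the ring oxygen O1; ring B has a free hydroxyl on C2′ and the pyran oxygen on C4′. The only stereocenter is C3 (R). It has no neighbour that could control it, so a reagent or catalyst must set it; being benzylic and tertiary, it must afterwards be kept away from carbonyl groups at C2 or C4 and from dehydrogenation to the isoflav-3-ene. The sensitive groups decide the end game: acid closes the 7-hydroxyl onto the C8 prenyl group and attacks the chromene, heterogeneous hydrogenation would reduce three alkenes, and the electron-rich phenols do not tolerate strong oxidants, so the last protecting groups must leave under neutral, non-reducing conditions. Two regiochemical questions remain: the prenyl group must enter ring A between its oxygens, and ring D must close onto O4′ and not O2′, although the carbon on C3′ is flanked by both. The enabling feature is ring B itself: C1′ (bound to C3), oxygen on C2′, carbon on C3′, oxygen on C4′ and hydrogen on C5′ and C6′ is the pattern formed when a vinylketene (C1′, C6′, C5′, C4′) combines with an oxygenated alkyne (C2′, C3′), and that union leaves O4′ free and O2′ masked.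

## Retrosynthesis

**29 to 28.** Only the two O–Si bonds are cut. Silyl ethers are preferred to acetal or benzyl protection because fluoride is the one deprotection that spares the chromene, both prenyl-type alkenes and the phenol beside the C8 prenyl group. The forward step asks only for complete cleavage of two aryl triisopropylsilyl ethers.

**28 to 26.** Ring D is opened at the O4′–C(CH3)2 bond and its C=C bond is taken back to a prenyl group, giving the ortho-prenylphenol 26. A finished chromene cannot be carried along once ring B is made late, and a propargyl ether rearrangement onto an unsubstituted C3′ would have to choose between C3′ and C5′. In 26 the choice is already made: O4′ is free, O2′ and O7 are silylated. The forward reaction must dehydrogenate and cyclise (through 27) the one prenyl group with a free phenol beside it, and leave C3–H, C4–H2 and the ring A prenyl group alone.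

**26 to 20 and 23 (key disconnection).** Four bonds of ring B are cut: C1′–C6′, C1′–C2′, C3′–C4′ and C4′–C5′. The neighbouring cuts, which join a finished ring B to C3, need either an sp3–sp2 coupling at a secondary stereogenic carbon or an enolate arylation that puts a carbonyl next to C3. Here ring B shrinks to a four-carbon diazo enone side chain on C3 (20) and a seven-carbon silyl ynol ether (23). The forward cascade (through 24 and 25) must show clean vinyl migration, one [2+2] regiochemistry and indifference to the prenyl alkenes. It returns the O4′/O2′ differentiation that the previous paragraph needs.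

**23 to 21.** The ynol ether is cut at its O–Si bond and at the alkyne carbon that comes from a one-carbon reagent, which leads to the ester 21 through ynolate 22. This is shorter than building the skipped enyne first and oxidising its acetylide. The forward step asks for carbonyl addition of a carbenoid to outrun α-deprotonation of the β,γ-unsaturated ester.

**20 to 18 to 17.** The diazo group is taken back to a CH2 group (through the activated diketone 19) and the vinyl–carbonyl bond is cut, giving Weinreb amide 17. The diazo carbon cannot be introduced as a nucleophile without unstable diazoalkanes, so transfer onto the enolate of 18 is the practical choice. Regiochemistry is not an issue, because the vinyl side of 18 has no α-hydrogen.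

**17 to 16 to 15.** After removal of the silyl group, ring C is opened at O1–C2 to a phenol and a primary alcohol. Cutting here and not at C4–C4a keeps the stereocenter out of the bond-forming event. Ring size, not a protecting group, decides between O1 and O7, since O7 cannot reach C2.

**15 to 14 to 12.** The amide C–N bond is cut back to the γ-lactone, and the phenols are masked as methoxymethyl ethers (removed through 13). The lactone is the stable, purifiable carrier of the stereocenter; the acetals must go while the molecule is still a lactone, because an open hydroxy amide would relactonise during their removal.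

**12 to 10 to 9.** The lactone C–O bond is opened to the hydroxy acid 11, its CH2OH is taken back to the methyl ester of 10, and the C3–H bond is cut by dehydrogenation to the alkylidene succinate 9. An oxidative desymmetrisation of a four-membered ketone was weighed for the same lactone and set aside: it needs a ketene cycloaddition on a ring A alkene that already bears the prenyl group. Catalytic hydrogenation of 9 is directed by the carboxylate and is blind to the prenyl group.

**9 to 7 and 8.** The C3=C4 bond is cut: aldehyde 7 supplies C4, dimethyl succinate 8 supplies C3, C2 and the two carbons that become C1′ and C4′. One condensation replaces a multi-step chain extension.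

**7 to 5 to 2 to 1 (with 3).** The formyl and prenyl C–C bonds are cut back to resorcinol 1 through aryllithiums 6 and 4. Two ortho-metalations place the prenyl group between the oxygens without the mixtures of electrophilic prenylation.

## Roads not taken

**Alternative 1:** The cut is at C3–C4 and O1–C2, with C2 at the acid oxidation level. In the forward step a carbonate base expels sulfinate from the ring A sulfone A2 to give an ortho-quinone methide, while a chiral isothiourea turns the ring B aryl ester A3 into an ammonium enolate; Michael addition and lactonisation give dihydrocoumarin A1.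
- Merits: both aromatic rings arrive finished, ring C and C3 form in one catalytic step, and the sequence after fragment synthesis is shorter than the chosen one. In convergence this road is better.
- Weak points: C3 of A1 is an α-aryl lactone carbon formed under base with no second stereocenter to hold it, so loss of enantiopurity is a real risk. C2 must then be reduced from carbonyl to methylene by ring opening and reclosure. The base forces acetal protection, whose acidic removal at the end endangers the chromene and the prenylphenol.
- Comparison: the chosen plan sets C3 where it is never acidic, makes ring C at the right oxidation level and ends with fluoride only. It pays with a longer linear sequence.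

**Alternative 2:** The cut is at C4a–C5 of ring A. In the forward step two equivalents of a lithium amide convert the acyclic diketone A5 into its dianion; the terminal carbanion (C4a) adds to C5 of the β-methoxy enone, methoxide leaves and enolisation gives the resorcinol A4.
- Merits: the prenyl group sits between the oxygens by construction and no aryl metalation is needed.
- Weak points: A5 is a long tricarbonyl chain that already carries the stereocenter and rings B and D, so the route is linear and the stereocenter must be made earlier by a separate asymmetric step. Tricarbonyl chains of this kind close easily through oxygen to pyranones. Ring B again carries an acetal that needs acid at the end.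
- Comparison: the only respect in which this road matches the chosen one is the regiochemical certainty of ring A. The chosen plan reaches the same pattern from 1 in three steps (steps 1 to 3) and spends its key step on ring B, the ring that is hard to buy.

**Alternative 3:** The cut is at C3–C1′ and C4–C4a. In the forward step the aryllithium from bromide A7 adds to the vinylboronic ester A9, and a palladium catalyst with a chiral ferrocenyl bisphosphine and a triflate salt couples the boron ate complex with the ring A bromide A8. Ring B migrates from boron to C3 as C4 bonds to ring A, giving boronate A6.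
- Merits: three simple pieces, two C–C bonds and the stereocenter in one catalytic step. On paper this is the shortest road and it is better than the chosen plan in step economy.
- Weak points: both aryl partners are ortho-substituted and electron-rich (slow oxidative addition for A8, hindered migration for the ring from A7), the situation in which selectivity of such couplings tends to fall. The boron of A6 must then be exchanged for CH2–O by one-carbon homologation of a hindered secondary benzylic boronate before ring C can close. The ring B acetal again needs acid at the end.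
- Comparison: the chosen plan sets against this a stereocenter from a hydrogenation class with very wide precedent, bond formations at unhindered centres, and a ring B that emerges with O4′ and O2′ already differentiated and silyl-protected.

Key step: step 14

Remark (assumption on the chemistry): the (S,S) ligand in step 5 is assumed, by analogy with other β-aryl itaconate half-esters, to give the R acid; if the sense is opposite, the antipodal ligand is used and nothing else changes.

Remark (assumption on supply): ethyl 4-methylpent-3-enoate (21) is taken as a purchasable ester.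

Abbreviations: prenyl = 3-methylbut-2-en-1-yl; MOMCl = chloromethyl methyl ether; TMEDA = N,N,N′,N′-tetramethylethylenediamine; cod = cycloocta-1,5-diene; (S,S)-Et-DuPhos = 1,2-bis[(2S,5S)-2,5-diethylphospholan-1-yl]benzene; DIAD = diisopropyl azodicarboxylate; LiTMP = lithium 2,2,6,6-tetramethylpiperidide; MsN3 = methanesulfonyl azide; DDQ = 2,3-dichloro-5,6-dicyano-1,4-benzoquinone.

## Route

Step 1
Reactants: 1 resorcinol
Product: 2 1,3-bis(methoxymethoxy)benzene
Conditions: NaH, MOMCl, DMF, 0 → 25 °C
Reagents that add atoms: chloromethyl methyl ether, COCCl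
Why: Double Williamson etherification of the bis-phenoxide; the acetal ethers direct the ortho-lithiations of steps 2 and 3 and survive the strongly basic Stobbe condensation.

Step 2
Reactants: 2 1,3-bis(methoxymethoxy)benzene; 3 prenyl bromide
Product: 5 1,3-bis(methoxymethoxy)-2-prenylbenzene, via aryllithium 4 (not isolated)
Conditions: n-BuLi, THF, 0 → 25 °C; CuI (10 mol%), then 3, −78 → 25 °C
Reagents that add atoms: none
Why: Directed ortho-metalation: the position between the two acetal oxygens is coordinated from both sides and is lithiated first, and copper-mediated allylic substitution on the primary bromide should give the unrearranged (SN2) prenyl arene.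

Step 3
Reactants: 5 1,3-bis(methoxymethoxy)-2-prenylbenzene
Product: 7 2,4-bis(methoxymethoxy)-3-prenylbenzaldehyde, via aryllithium 6 (not isolated)
Conditions: n-BuLi, TMEDA, THF, 0 °C; DMF, −78 → 0 °C; aq. NH4Cl
Reagents that add atoms: N,N-dimethylformamide, CN(C)C=O
Why: Second directed ortho-metalation at the only ring position still next to an acetal oxygen, followed by formylation of aryllithium 6; the aldehyde carbon becomes C4.

Step 4
Reactants: 7 2,4-bis(methoxymethoxy)-3-prenylbenzaldehyde; 8 dimethyl succinate
Product: 9 (3E)-4-[2,4-bis(methoxymethoxy)-3-prenylphenyl]-3-(methoxycarbonyl)but-3-enoic acid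
Conditions: KOt-Bu, t-BuOH, 60 °C; then cold 1 M HCl to pH 3
Reagents that add atoms: none
Why: Stobbe condensation: aldol addition of the succinate enolate, lactonisation to the paraconic ester and E1cB ring opening give the half-ester as the E alkene (aryl trans to the ester) and join the future C4 and C3.

Step 5
Reactants: 9 (3E)-4-[2,4-bis(methoxymethoxy)-3-prenylphenyl]-3-(methoxycarbonyl)but-3-enoic acid
Product: 10 (3R)-4-[2,4-bis(methoxymethoxy)-3-prenylphenyl]-3-(methoxycarbonyl)butanoic acid
Conditions: [Rh(cod)((S,S)-Et-DuPhos)]BF4 (1 mol%), NaOMe (10 mol%), H2 (5 bar), MeOH, 25 °C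
Reagents that add atoms: none
Why: Asymmetric hydrogenation of a β-aryl itaconate half-ester: carboxylate and alkene chelate the cationic monovalent rhodium centre and the C2-symmetric bisphospholane decides the face of hydrogen delivery, which sets C3 (catalyst control, R); the prenyl alkene is trisubstituted and has no chelating group, so it should not be reduced.

Step 6
Reactants: 10 (3R)-4-[2,4-bis(methoxymethoxy)-3-prenylphenyl]-3-(methoxycarbonyl)butanoic acid
Product: 12 (4R)-4-{[2,4-bis(methoxymethoxy)-3-prenylphenyl]methyl}oxolan-2-one, via hydroxy acid 11 (not isolated)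
Conditions: LiBEt3H, THF, 0 °C; then 1 M HCl, 25 °C
Reagents that add atoms: none
Why: Chemoselective ester reduction: the acid becomes its lithium carboxylate, which triethylborohydride does not reduce, the methyl ester goes to the primary alcohol 11, and acidification closes the γ-lactone; the reagent is a poor base, so the stereocenter should not be enolised.

Step 7
Reactants: 12 (4R)-4-{[2,4-bis(methoxymethoxy)-3-prenylphenyl]methyl}oxolan-2-one
Product: 14 (4R)-4-[(2,4-dihydroxy-3-prenylphenyl)methyl]oxolan-2-one, via bis(trimethylsilyl) ether 13 (not isolated)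
Conditions: Me3SiOTf, 2,2′-bipyridyl, MeCN, 0 → 25 °C; then H2O
Reagents that add atoms: none
Why: Cleavage of aryl methoxymethyl ethers with silyl triflate and bipyridyl: each aryl acetal is converted into the aryl trimethylsilyl ether, which water hydrolyses; no free protic acid is present, so the phenols next to the prenyl group should not cyclise and the lactone stays closed.

Step 8
Reactants: 14 (4R)-4-[(2,4-dihydroxy-3-prenylphenyl)methyl]oxolan-2-one
Product: 15 (3R)-4-(2,4-dihydroxy-3-prenylphenyl)-3-(hydroxymethyl)-N-methoxy-N-methylbutanamide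
Conditions: MeNHOMe·HCl, AlMe3 (excess), CH2Cl2, 0 → 25 °C; aq. potassium sodium tartrate
Reagents that add atoms: N,O-dimethylhydroxylamine hydrochloride, CNOC.Cl
Why: Weinreb aminolysis of a γ-lactone by the aluminium amide; the phenols are carried as aluminium phenoxides, and ring opening frees the primary alcohol for ring C while installing the acyl group for step 11.

Step 9
Reactants: 15 (3R)-4-(2,4-dihydroxy-3-prenylphenyl)-3-(hydroxymethyl)-N-methoxy-N-methylbutanamide
Product: 16 2-[(3R)-7-hydroxy-8-prenylchroman-3-yl]-N-methoxy-N-methylacetamide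
Conditions: PPh3, DIAD, THF (0.01 M), 0 → 25 °C
Reagents that add atoms: none
Why: Intramolecular Mitsunobu etherification: the ortho phenoxide displaces the alkoxyphosphonium group in a 6-exo-tet closure that forms O1–C2 and ring C; O7 cannot reach the activated carbon, high dilution suppresses intermolecular etherification, and C3 is not a reacting centre.

Step 10
Reactants: 16 2-[(3R)-7-hydroxy-8-prenylchroman-3-yl]-N-methoxy-N-methylacetamide
Product: 17 N-methoxy-N-methyl-2-[(3R)-8-prenyl-7-(triisopropylsilyloxy)chroman-3-yl]acetamide
Conditions: i-Pr3SiCl, imidazole, DMF, 25 °C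
Reagents that add atoms: chlorotriisopropylsilane, CC(C)[Si](Cl)(C(C)C)C(C)C
Why: Silylation of the remaining phenol; the triisopropylsilyl ether is chosen because it should withstand the Grignard reagent, the amide base, the aqueous amine of the diazo transfer and the quinone oxidant, yet leaves with fluoride.

Step 11
Reactants: 17 N-methoxy-N-methyl-2-[(3R)-8-prenyl-7-(triisopropylsilyloxy)chroman-3-yl]acetamide
Product: 18 1-[(3R)-8-prenyl-7-(triisopropylsilyloxy)chroman-3-yl]but-3-en-2-one
Conditions: CH2=CHMgBr, THF, −78 → 0 °C; inverse quench into cold 1 M HCl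
Reagents that add atoms: vinylmagnesium bromide, C=C[Mg]Br
Why: Weinreb ketone synthesis: the chelated tetrahedral magnesium adduct prevents a second addition, and the acidic quench protonates the liberated amine before it can add to the new terminal enone.

Step 12
Reactants: 18 1-[(3R)-8-prenyl-7-(triisopropylsilyloxy)chroman-3-yl]but-3-en-2-one
Product: 20 1-diazo-1-[(3R)-8-prenyl-7-(triisopropylsilyloxy)chroman-3-yl]but-3-en-2-one, via trifluoroacetyl diketone 19 (not isolated)
Conditions: LiN(SiMe3)2, THF, −78 °C; CF3CO2CH2CF3; then MsN3, Et3N, H2O, MeCN, 25 °C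
Reagents that add atoms: methanesulfonyl azide, CS(=O)(=O)N=[N+]=[N-]
Why: Detrifluoroacetylative diazo transfer (Regitz-type): the kinetic enolate can only form at the CH2 next to C3, is C-trifluoroacetylated to 19, and the activated diketone takes the diazo group from the sulfonyl azide with loss of trifluoroacetate; the method suits base-sensitive enones, and C3 is not acidic in 18, 19 or 20.

Step 13
Reactants: 21 ethyl 4-methylpent-3-enoate
Product: 23 5-methyl-1-(triisopropylsilyloxy)hex-4-en-1-yne, via lithium ynolate 22 (not isolated)
Conditions: CH2Br2, LiTMP, THF, −78 °C; 21; LiN(SiMe3)2; n-BuLi, −78 → 25 °C; then i-Pr3SiCl, 0 → 25 °C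
Reagents that add atoms: dibromomethane, BrCBr; chlorotriisopropylsilane, CC(C)[Si](Cl)(C(C)C)C(C)C
Why: Kowalski ester homologation stopped at the ynolate: (dibromomethyl)lithium adds to the ester, the dibromo ketone enolate undergoes bromine–lithium exchange and 1,2-shift of the alkyl group to give ynolate 22, and the bulky silyl chloride traps it on oxygen.

Step 14
Reactants: 20 1-diazo-1-[(3R)-8-prenyl-7-(triisopropylsilyloxy)chroman-3-yl]but-3-en-2-one; 23 5-methyl-1-(triisopropylsilyloxy)hex-4-en-1-yne
Product: 26 (3R)-3-[4-hydroxy-3-prenyl-2-(triisopropylsilyloxy)phenyl]-8-prenyl-7-(triisopropylsilyloxy)chroman, via vinylketene 24 (not isolated), via vinylcyclobutenone 25 (not isolated)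
Conditions: hν (medium-pressure Hg lamp, Pyrex filter), 23 (1.5 equiv), ClCH2CH2Cl, 25 °C; then 80 °C
Reagents that add atoms: none
Why: Direct irradiation of the diazo enone expels N2 with 1,2-shift of the vinyl group to the former diazo carbon (photochemical Wolff rearrangement), which forms C1′–C6′ and gives vinylketene 24 whose carbonyl carbon is the future C4′. The silyl ynol ether adds across the ketene C=C in a polar [2+2] cycloaddition in which its prenyl-bearing β-carbon bonds to the ketene carbonyl carbon (C3′–C4′) and its oxygenated carbon to C1′ (C1′–C2′), giving 4-vinylcyclobutenone 25. Under light or on warming to 80 °C, 25 opens by four-electron electrocyclic cleavage of the C1′–C4′ bond to a dienylketene, and ring B closes by a six-electron disrotatory electrocyclisation that forms C4′–C5′; tautomerisation of the cyclohexadienone gives the phenol. The closest known reaction type is the Danheiser benzannulation in its photochemical form, in which α-diazo enones and siloxyalkynes give resorcinol monosilyl ethers. No stereocenter is created; C3 is a spectator on C1′ and should keep its configuration because the cascade is neutral and never places a carbonyl group, a carbanion or a double bond at C3. The step needs one [2+2] regiochemistry, secured by the polarity of the partners (nucleophilic β-carbon of the ynol ether, electrophilic ketene carbonyl carbon), and chemoselectivity for the ynol ether over the two prenyl alkenes, which are far too weakly nucleophilic to intercept the ketene. It also needs vinyl migration to outrun 1,2-hydride shift from C3–H, which direct, unsensitised irradiation favours. The product has O4′ free and O2′ silylated with the prenyl group between them, the differentiation used in step 15.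

Step 15
Reactants: 26 (3R)-3-[4-hydroxy-3-prenyl-2-(triisopropylsilyloxy)phenyl]-8-prenyl-7-(triisopropylsilyloxy)chroman
Product: 28 (3R)-3-[2,2-dimethyl-5-(triisopropylsilyloxy)-2H-chromen-6-yl]-8-prenyl-7-(triisopropylsilyloxy)chroman, via ortho-quinone methide 27 (not isolated)
Conditions: DDQ (1.1 equiv), toluene, 25 → 60 °C
Reagents that add atoms: none
Why: Oxidative cyclisation of an ortho-prenylphenol: the quinone abstracts hydride from the benzylic–allylic CH2 beside the free phenol to give ortho-quinone methide 27, which closes by oxa-6π electrocyclisation to the 2,2-dimethyl-2H-chromene; only the C3′ prenyl group has a free phenol next to it (O4′), so ring D closes on O4′ and the ring A prenyl group cannot follow.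

Step 16
Reactants: 28 (3R)-3-[2,2-dimethyl-5-(triisopropylsilyloxy)-2H-chromen-6-yl]-8-prenyl-7-(triisopropylsilyloxy)chroman
Product: 29 (3R)-3-(5-hydroxy-2,2-dimethyl-2H-chromen-6-yl)-8-prenylchroman-7-ol
Conditions: Bu4NF, THF, 0 °C; aq. NH4Cl
Reagents that add atoms: none
Why: Fluoride cleavage of both aryl silyl ethers under neutral, non-reducing conditions; chromene, prenyl group and C3 are not affected, and the ammonium chloride quench avoids acid-promoted closure of the 7-hydroxyl onto the C8 prenyl group.

## Compound list

1 | resorcinol (benzene-1,3-diol) | Oc1cccc(O)c1 | starting material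
2 | 1,3-bis(methoxymethoxy)benzene | COCOc1cccc(OCOC)c1 | intermediate
3 | prenyl bromide (1-bromo-3-methylbut-2-ene) | CC(C)=CCBr | starting material
4 | [2,6-bis(methoxymethoxy)phenyl]lithium | [Li]c1c(OCOC)cccc1OCOC | intermediate (not isolated)
5 | 1,3-bis(methoxymethoxy)-2-prenylbenzene | COCOc1cccc(OCOC)c1CC=C(C)C | intermediate
6 | [2,4-bis(methoxymethoxy)-3-prenylphenyl]lithium | [Li]c1ccc(OCOC)c(CC=C(C)C)c1OCOC | intermediate (not isolated)
7 | 2,4-bis(methoxymethoxy)-3-prenylbenzaldehyde | O=Cc1ccc(OCOC)c(CC=C(C)C)c1OCOC | intermediate
8 | dimethyl succinate | COC(=O)CCC(=O)OC | starting material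
9 | (3E)-4-[2,4-bis(methoxymethoxy)-3-prenylphenyl]-3-(methoxycarbonyl)but-3-enoic acid | COC(=O)/C(CC(=O)O)=C/c1ccc(OCOC)c(CC=C(C)C)c1OCOC | intermediate
10 | (3R)-4-[2,4-bis(methoxymethoxy)-3-prenylphenyl]-3-(methoxycarbonyl)butanoic acid | OC(=O)C[C@@H](Cc1ccc(OCOC)c(CC=C(C)C)c1OCOC)C(=O)OC | intermediate
11 | (3R)-4-[2,4-bis(methoxymethoxy)-3-prenylphenyl]-3-(hydroxymethyl)butanoic acid | OC(=O)C[C@@H](Cc1ccc(OCOC)c(CC=C(C)C)c1OCOC)CO | intermediate (not isolated)
12 | (4R)-4-{[2,4-bis(methoxymethoxy)-3-prenylphenyl]methyl}oxolan-2-one | O=C1C[C@@H](Cc2ccc(OCOC)c(CC=C(C)C)c2OCOC)CO1 | intermediate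
13 | (4R)-4-{[3-prenyl-2,4-bis(trimethylsilyloxy)phenyl]methyl}oxolan-2-one | O=C1C[C@@H](Cc2ccc(O[Si](C)(C)C)c(CC=C(C)C)c2O[Si](C)(C)C)CO1 | intermediate (not isolated)
14 | (4R)-4-[(2,4-dihydroxy-3-prenylphenyl)methyl]oxolan-2-one | O=C1C[C@@H](Cc2ccc(O)c(CC=C(C)C)c2O)CO1 | intermediate
15 | (3R)-4-(2,4-dihydroxy-3-prenylphenyl)-3-(hydroxymethyl)-N-methoxy-N-methylbutanamide | CON(C)C(=O)C[C@@H](Cc1ccc(O)c(CC=C(C)C)c1O)CO | intermediate
16 | 2-[(3R)-7-hydroxy-8-prenylchroman-3-yl]-N-methoxy-N-methylacetamide | CC(C)=CCc1c(O)ccc2c1OC[C@@H](CC(=O)N(C)OC)C2 | intermediate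
17 | N-methoxy-N-methyl-2-[(3R)-8-prenyl-7-(triisopropylsilyloxy)chroman-3-yl]acetamide | CC(C)=CCc1c(O[Si](C(C)C)(C(C)C)C(C)C)ccc2c1OC[C@@H](CC(=O)N(C)OC)C2 | intermediate
18 | 1-[(3R)-8-prenyl-7-(triisopropylsilyloxy)chroman-3-yl]but-3-en-2-one | CC(C)=CCc1c(O[Si](C(C)C)(C(C)C)C(C)C)ccc2c1OC[C@@H](CC(=O)C=C)C2 | intermediate
19 | 1,1,1-trifluoro-3-[(3R)-8-prenyl-7-(triisopropylsilyloxy)chroman-3-yl]hex-5-ene-2,4-dione (both configurations at the carbon between the carbonyl groups, or its enol) | CC(C)=CCc1c(O[Si](C(C)C)(C(C)C)C(C)C)ccc2c1OC[C@@H](C(C(=O)C=C)C(=O)C(F)(F)F)C2 | intermediate (not isolated)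
20 | 1-diazo-1-[(3R)-8-prenyl-7-(triisopropylsilyloxy)chroman-3-yl]but-3-en-2-one | CC(C)=CCc1c(O[Si](C(C)C)(C(C)C)C(C)C)ccc2c1OC[C@@H](C(=[N+]=[N-])C(=O)C=C)C2 | intermediate
21 | ethyl 4-methylpent-3-enoate | CCOC(=O)CC=C(C)C | starting material
22 | lithium 5-methylhex-4-en-1-yn-1-olate | CC(C)=CCC#C[O-].[Li+] | intermediate (not isolated)
23 | 5-methyl-1-(triisopropylsilyloxy)hex-4-en-1-yne | CC(C)=CCC#CO[Si](C(C)C)(C(C)C)C(C)C | intermediate
24 | 2-[(3R)-8-prenyl-7-(triisopropylsilyloxy)chroman-3-yl]buta-1,3-dien-1-one | CC(C)=CCc1c(O[Si](C(C)C)(C(C)C)C(C)C)ccc2c1OC[C@@H](C(C=C)=C=O)C2 | intermediate (not isolated)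
25 | 4-ethenyl-2-prenyl-4-[(3R)-8-prenyl-7-(triisopropylsilyloxy)chroman-3-yl]-3-(triisopropylsilyloxy)cyclobut-2-en-1-one (both configurations at the ring carbon C4) | CC(C)=CCc1c(O[Si](C(C)C)(C(C)C)C(C)C)ccc2c1OC[C@@H](C1(C=C)C(=O)C(CC=C(C)C)=C1O[Si](C(C)C)(C(C)C)C(C)C)C2 | intermediate (not isolated)
26 | (3R)-3-[4-hydroxy-3-prenyl-2-(triisopropylsilyloxy)phenyl]-8-prenyl-7-(triisopropylsilyloxy)chroman | CC(C)=CCc1c(O[Si](C(C)C)(C(C)C)C(C)C)ccc2c1OC[C@@H](c1ccc(O)c(CC=C(C)C)c1O[Si](C(C)C)(C(C)C)C(C)C)C2 | intermediate
27 | 6-(3-methylbut-2-en-1-ylidene)-4-[(3R)-8-prenyl-7-(triisopropylsilyloxy)chroman-3-yl]-5-(triisopropylsilyloxy)cyclohexa-2,4-dien-1-one | CC(C)=CCc1c(O[Si](C(C)C)(C(C)C)C(C)C)ccc2c1OC[C@@H](C1=C(O[Si](C(C)C)(C(C)C)C(C)C)C(=CC=C(C)C)C(=O)C=C1)C2 | intermediate (not isolated)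
28 | (3R)-3-[2,2-dimethyl-5-(triisopropylsilyloxy)-2H-chromen-6-yl]-8-prenyl-7-(triisopropylsilyloxy)chroman | CC(C)=CCc1c(O[Si](C(C)C)(C(C)C)C(C)C)ccc2c1OC[C@@H](c1ccc3c(c1O[Si](C(C)C)(C(C)C)C(C)C)C=CC(C)(C)O3)C2 | intermediate
29 | (3R)-3-(5-hydroxy-2,2-dimethyl-2H-chromen-6-yl)-8-prenylchroman-7-ol | CC(C)=CCc1c(O)ccc2c1OC[C@@H](c1ccc3c(c1O)C=CC(C)(C)O3)C2 | target

## Step count and risks

Total step count: 16. Longest linear sequence: 15 steps (steps 1 to 12 and 14 to 16, from 1); step 13 is a one-step branch.

Least certain steps:

- **Step 14 (key step).** The Wolff migration may lose to 1,2-hydride shift from C3–H, because the bulky substituent on the diazo carbon disfavours the reactive conformer. The ketene may also be consumed by oligomerisation or by acylating the product phenol. In addition, 20 is a terminal enone and a diazo compound at once and may decay by intermolecular dipolar cycloaddition before it is irradiated. Fallback, from 16 back to 26, generating 24 thermally without diazo compound or light: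
  - KOH in aqueous ethanol hydrolyses 16 to 2-[(3R)-7-hydroxy-8-prenylchroman-3-yl]acetic acid F1.
  - i-Pr3SiOTf and 2,6-lutidine give triisopropylsilyl 2-[(3R)-8-prenyl-7-(triisopropylsilyloxy)chroman-3-yl]acetate F2.
  - Oxalyl chloride with catalytic DMF converts the silyl ester into 2-[(3R)-8-prenyl-7-(triisopropylsilyloxy)chroman-3-yl]acetyl chloride F3.
  - Et3N in excess ethyl vinyl ether dehydrochlorinates F3 to the aldoketene, which is trapped by [2+2] cycloaddition as 3-ethoxy-2-[(3R)-8-prenyl-7-(triisopropylsilyloxy)chroman-3-yl]cyclobutan-1-one F4.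
  - Mild base eliminates ethanol toward the substituted α-carbon to give 2-[(3R)-8-prenyl-7-(triisopropylsilyloxy)chroman-3-yl]cyclobut-2-en-1-one F5.
  - Heating F5 with 23 in toluene at 80 to 110 °C opens the four-membered ring to 24 and runs the thermal form of the same benzannulation to 26.

- **Step 12.** Conjugate addition of triethylamine or the sulfonamide anion to the unsubstituted enone, and oligomerisation of the enone, may compete with diazo transfer. Fallback, from 17 back to 26, carrying the alkene with a traceless silyl group:
  - (E)-Me3SiCH=CHLi adds to 17 to give (3E)-1-[(3R)-8-prenyl-7-(triisopropylsilyloxy)chroman-3-yl]-4-(trimethylsilyl)but-3-en-2-one F6, a β-silyl enone that resists polymerisation and conjugate addition.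
  - The same diazo transfer gives (3E)-1-diazo-1-[(3R)-8-prenyl-7-(triisopropylsilyloxy)chroman-3-yl]-4-(trimethylsilyl)but-3-en-2-one F7.
  - Irradiation with 23 as in step 14 gives (3R)-3-[4-hydroxy-3-prenyl-2-(triisopropylsilyloxy)-5-(trimethylsilyl)phenyl]-8-prenyl-7-(triisopropylsilyloxy)chroman F8.
  - Ipso-protodesilylation of F8 at C5′, activated by the ortho hydroxyl and the para silyloxy group, with pyridinium p-toluenesulfonate in methanol gives 26.

- **Step 15.** The quinone may also abstract hydride at C4 or C3 (dehydrogenation toward the isoflavene) or at the benzylic–allylic CH2 of the ring A prenyl group, since ring A is an electron-rich diether. Fallback, from 26 back to 28, without a hydride-abstracting oxidant: N-(phenylselanyl)phthalimide with a trace of camphorsulfonic acid cyclises the phenol onto its prenyl group in the 6-endo mode to give (3R)-3-[2,2-dimethyl-3-(phenylselanyl)-5-(triisopropylsilyloxy)-3,4-dihydro-2H-chromen-6-yl]-8-prenyl-7-(triisopropylsilyloxy)chroman F9. H2O2 in THF then oxidises selenium, and syn-elimination of the selenoxide, possible only toward the benzylic CH2, gives 28.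

- **Step 3.** Lateral deprotonation of the prenyl CH2, which is benzylic, allylic and flanked by two coordinating acetals, may compete with ring lithiation. Fallback, from 2 back to 7, fixing the site of lithiation with a halogen:
  - N-bromosuccinimide in acetonitrile gives 1-bromo-2,4-bis(methoxymethoxy)benzene F10.
  - Lithium diisopropylamide at −78 °C deprotonates between the acetals, and CuI with 3 gives 1-bromo-2,4-bis(methoxymethoxy)-3-prenylbenzene F11.
  - Bromine–lithium exchange with n-BuLi at −78 °C gives 6, which DMF converts to 7.

- **Step 5.** The ortho acetal may disturb the chelate and erode face selectivity, or the catalyst may slowly reduce or isomerise the prenyl alkene. Fallback, from 9 back to 10, by resolution: magnesium in methanol reduces the conjugated alkene to racemic 4-[2,4-bis(methoxymethoxy)-3-prenylphenyl]-3-(methoxycarbonyl)butanoic acid F12. Crystallisation with one enantiomer of 1-phenylethylamine (the one that precipitates the R acid) gives the 1-phenylethylammonium salt of 10, F13, and acidification returns 10.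

- **Step 13.** The carbenoid may deprotonate the acidic α-position of the β,γ-unsaturated ester instead of adding to the carbonyl group, and the alkene may migrate into conjugation. Fallback, from 3 back to 23: HC≡CMgBr with catalytic CuCl alkylates on 3 to give 5-methylhex-4-en-1-yne F14. n-BuLi and then t-BuOOLi oxidise the lithium acetylide to 22, which i-Pr3SiCl traps as 23.

## Further compounds

F1 | step 14 | 2-[(3R)-7-hydroxy-8-prenylchroman-3-yl]acetic acid | CC(C)=CCc1c(O)ccc2c1OC[C@@H](CC(=O)O)C2
F2 | step 14 | triisopropylsilyl 2-[(3R)-8-prenyl-7-(triisopropylsilyloxy)chroman-3-yl]acetate | CC(C)=CCc1c(O[Si](C(C)C)(C(C)C)C(C)C)ccc2c1OC[C@@H](CC(=O)O[Si](C(C)C)(C(C)C)C(C)C)C2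
F3 | step 14 | 2-[(3R)-8-prenyl-7-(triisopropylsilyloxy)chroman-3-yl]acetyl chloride | CC(C)=CCc1c(O[Si](C(C)C)(C(C)C)C(C)C)ccc2c1OC[C@@H](CC(=O)Cl)C2
F4 | step 14 | 3-ethoxy-2-[(3R)-8-prenyl-7-(triisopropylsilyloxy)chroman-3-yl]cyclobutan-1-one (mixture at the two ring carbons) | CC(C)=CCc1c(O[Si](C(C)C)(C(C)C)C(C)C)ccc2c1OC[C@@H](C1C(=O)CC1OCC)C2
F5 | step 14 | 2-[(3R)-8-prenyl-7-(triisopropylsilyloxy)chroman-3-yl]cyclobut-2-en-1-one | CC(C)=CCc1c(O[Si](C(C)C)(C(C)C)C(C)C)ccc2c1OC[C@@H](C1=CCC1=O)C2
F6 | step 12 | (3E)-1-[(3R)-8-prenyl-7-(triisopropylsilyloxy)chroman-3-yl]-4-(trimethylsilyl)but-3-en-2-one | CC(C)=CCc1c(O[Si](C(C)C)(C(C)C)C(C)C)ccc2c1OC[C@@H](CC(=O)/C=C/[Si](C)(C)C)C2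
F7 | step 12 | (3E)-1-diazo-1-[(3R)-8-prenyl-7-(triisopropylsilyloxy)chroman-3-yl]-4-(trimethylsilyl)but-3-en-2-one | CC(C)=CCc1c(O[Si](C(C)C)(C(C)C)C(C)C)ccc2c1OC[C@@H](C(=[N+]=[N-])C(=O)/C=C/[Si](C)(C)C)C2
F8 | step 12 | (3R)-3-[4-hydroxy-3-prenyl-2-(triisopropylsilyloxy)-5-(trimethylsilyl)phenyl]-8-prenyl-7-(triisopropylsilyloxy)chroman | CC(C)=CCc1c(O[Si](C(C)C)(C(C)C)C(C)C)ccc2c1OC[C@@H](c1cc([Si](C)(C)C)c(O)c(CC=C(C)C)c1O[Si](C(C)C)(C(C)C)C(C)C)C2
F9 | step 15 | (3R)-3-[2,2-dimethyl-3-(phenylselanyl)-5-(triisopropylsilyloxy)-3,4-dihydro-2H-chromen-6-yl]-8-prenyl-7-(triisopropylsilyloxy)chroman (both configurations at the selenium-bearing carbon) | CC(C)=CCc1c(O[Si](C(C)C)(C(C)C)C(C)C)ccc2c1OC[C@@H](c1ccc3c(c1O[Si](C(C)C)(C(C)C)C(C)C)CC([Se]c1ccccc1)C(C)(C)O3)C2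
F10 | step 3 | 1-bromo-2,4-bis(methoxymethoxy)benzene | COCOc1ccc(Br)c(OCOC)c1
F11 | step 3 | 1-bromo-2,4-bis(methoxymethoxy)-3-prenylbenzene | COCOc1ccc(Br)c(OCOC)c1CC=C(C)C
F12 | step 5 | racemic 4-[2,4-bis(methoxymethoxy)-3-prenylphenyl]-3-(methoxycarbonyl)butanoic acid | OC(=O)CC(Cc1ccc(OCOC)c(CC=C(C)C)c1OCOC)C(=O)OC
F13 | step 5 | 1-phenylethylammonium (3R)-4-[2,4-bis(methoxymethoxy)-3-prenylphenyl]-3-(methoxycarbonyl)butanoate (the amine is one enantiomer, written without its configuration) | CC([NH3+])c1ccccc1.[O-]C(=O)C[C@@H](Cc1ccc(OCOC)c(CC=C(C)C)c1OCOC)C(=O)OC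
F14 | step 13 | 5-methylhex-4-en-1-yne | CC(C)=CCC#C
A1 | alternative 1 | (3R)-7-(methoxymethoxy)-3-[5-(methoxymethoxy)-2,2-dimethyl-2H-chromen-6-yl]-8-prenyl-3,4-dihydro-2H-chromen-2-one | CC(C)=CCc1c(OCOC)ccc2c1OC(=O)[C@@H](c1ccc3c(c1OCOC)C=CC(C)(C)O3)C2
A2 | alternative 1 | 3-(methoxymethoxy)-6-[(4-methylbenzenesulfonyl)methyl]-2-prenylphenol | CC(C)=CCc1c(OCOC)ccc(CS(=O)(=O)c2ccc(C)cc2)c1O
A3 | alternative 1 | 4-nitrophenyl 2-[5-(methoxymethoxy)-2,2-dimethyl-2H-chromen-6-yl]acetate | O=C(Cc1ccc2c(c1OCOC)C=CC(C)(C)O2)Oc1ccc(cc1)[N+](=O)[O-]
A4 | alternative 2 | 4-{(2R)-3-(tert-butyldimethylsilyloxy)-2-[5-(methoxymethoxy)-2,2-dimethyl-2H-chromen-6-yl]propyl}-2-prenylbenzene-1,3-diol | CC(C)=CCc1c(O)ccc(C[C@@H](CO[Si](C)(C)C(C)(C)C)c2ccc3c(c2OCOC)C=CC(C)(C)O3)c1O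
A5 | alternative 2 | (1E,8R)-9-(tert-butyldimethylsilyloxy)-1-methoxy-8-[5-(methoxymethoxy)-2,2-dimethyl-2H-chromen-6-yl]-4-prenylnon-1-ene-3,5-dione | CO/C=C/C(=O)C(CC=C(C)C)C(=O)CC[C@@H](CO[Si](C)(C)C(C)(C)C)c1ccc2c(c1OCOC)C=CC(C)(C)O2
A6 | alternative 3 | 2-{(1R)-2-[2,4-bis(tert-butyldimethylsilyloxy)-3-prenylphenyl]-1-[5-(methoxymethoxy)-2,2-dimethyl-2H-chromen-6-yl]ethyl}-4,4,5,5-tetramethyl-1,3,2-dioxaborolane | CC(C)=CCc1c(O[Si](C)(C)C(C)(C)C)ccc(C[C@@H](B2OC(C)(C)C(C)(C)O2)c2ccc3c(c2OCOC)C=CC(C)(C)O3)c1O[Si](C)(C)C(C)(C)C
A7 | alternative 3 | 6-bromo-5-(methoxymethoxy)-2,2-dimethyl-2H-chromene | COCOc1c(Br)ccc2c1C=CC(C)(C)O2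
A8 | alternative 3 | 1-bromo-2,4-bis(tert-butyldimethylsilyloxy)-3-prenylbenzene | CC(C)=CCc1c(O[Si](C)(C)C(C)(C)C)ccc(Br)c1O[Si](C)(C)C(C)(C)C
A9 | alternative 3 | 2-ethenyl-4,4,5,5-tetramethyl-1,3,2-dioxaborolane | C=CB1OC(C)(C)C(C)(C)O1
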